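**Plan**
- Retrosynthetic cuts: the depside ester C(=O)–O bond between the ring-A carbonyl and O4 of ring B, the O2–CH3 bond of ring B, the benzyl-protected carboxyl, then ring B itself at C1–C6.
- Enabling feature: ring B carries the carboxyl on C1, oxygens on C2 and C4 and the propyl group on C6. This is the resorcylate pattern of a linear 3,5,7-triketo ester folded by a C2-to-C7 aldol.
- Forward, ring B branch: a dioxinone is chain-extended twice (C-acetylation, then C-butanoylation of its dianion). Thermolysis with benzyl alcohol and aldol aromatisation then build ring B with a free 4-OH and a chelated 2-OH.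
- Forward, ring A branch and endgame: olivetol gives the ring-A acid by methylation, formylation and oxidation. The rings are joined at the 4-OH, the 2-OH is methylated and the benzyl ester is hydrogenolysed.
- Stereochemistry: none to set. The two sp3 centres of the transient aldol adduct vanish on aromatisation.

Key step: step 3

Assumption: the target has no stereocentre and no configurationally stable axis, so the SMILES defines a single achiral compound and no enantiocontrol is required.

**Step 1**
Reactants: 1 2,2,6-trimethyl-4H-1,3-dioxin-4-one
Product: 3 2,2-dimethyl-6-(2-oxopropyl)-4H-1,3-dioxin-4-one, via lithium dienolate 2 (not isolated)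
Conditions: LiHMDS (1.0 equiv), THF, −78 °C; AcCl (0.5 equiv), −78 °C; 1 M HCl quench
Reagents that add atoms: acetyl chloride, CC(=O)Cl
Why: Kinetic γ-deprotonation of the vinylogous ester gives the cross-conjugated dienolate, which undergoes a vinylogous Claisen C-acylation at its exocyclic carbon; half an equivalent of acetyl chloride is used because the more acidic product consumes a second equivalent of dienolate.

**Step 2**
Reactants: 3 2,2-dimethyl-6-(2-oxopropyl)-4H-1,3-dioxin-4-one; 4 N-methoxy-N-methylbutanamide
Product: 7 6-(2,4-dioxoheptyl)-2,2-dimethyl-4H-1,3-dioxin-4-one, via dilithium dianion 5 (not isolated), via tetrahedral Weinreb adduct 6 (not isolated)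
Conditions: LDA (2.2 equiv), THF, −78 °C; then 4, −78 to −30 °C; cold 1 M HCl quench
Reagents that add atoms: none
Why: The second deprotonation occurs at the terminal methyl, and this last-formed, most basic carbon of the dianion adds to the Weinreb amide (Claisen-type acylation of a 1,3-dicarbonyl dianion), the lithium-chelated adduct 6 keeping the new ketone masked until the acid quench so that neither over-addition nor proton exchange with the product can occur.

**Step 3**
Reactants: 7 6-(2,4-dioxoheptyl)-2,2-dimethyl-4H-1,3-dioxin-4-one; 8 benzyl alcohol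
Product: 12 benzyl 2,4-dihydroxy-6-propylbenzoate, via acylketene 9 (not isolated), via benzyl 3,5,7-trioxodecanoate 10 (not isolated), via cyclic aldol carbinol 11 (not isolated)
Conditions: BnOH (1.5 equiv), PhMe, 110 °C; then Cs2CO3 (2 equiv), i-PrOH/CH2Cl2, rt; then HCl in MeOH, rt
Reagents that add atoms: none
Why: Heating 7 triggers a retro-hetero-Diels–Alder loss of acetone to acylketene 9, whose ketene carbon is captured by benzyl alcohol to give the open 3,5,7-triketo ester 10. With carbonate, the C2 methylene of 10 (between the ester and the C3 ketone) is enolised and adds to the C7 propyl ketone in a 6-exo-trig intramolecular aldol, forming the bond that becomes C1–C6 of ring B and closing the six-membered carbocycle as carbinol 11; acid then drives dehydration and enolisation of the two remaining ring ketones to the phenols of 12. The closest known reaction type is the biomimetic resorcylate synthesis from diketo-dioxinones by ketene trapping followed by aldol aromatisation. No stereocentre is created in 12, and the two sp3 centres of 11 are erased on aromatisation. The step needs intermolecular alcohol capture to outrun attack of an enol oxygen on the ketene (pyranone formation), which the excess of an unhindered primary alcohol should secure, and it needs C2-to-C7 aldol closure in preference to Claisen closure onto the ester or lactonisation, which follows from the high acidity of the C2–H, the greater electrophilicity of a ketone over an ester and the use of a mild base before any acid is added. The product has a free 4-hydroxyl and a 2-hydroxyl hydrogen-bonded to the ester, the differentiation used in steps 7 and 8.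

**Step 4**
Reactants: 13 olivetol (5-pentylbenzene-1,3-diol)
Product: 14 1,3-dimethoxy-5-pentylbenzene
Conditions: MeI, K2CO3, acetone, reflux
Reagents that add atoms: iodomethane, CI
Why: Williamson etherification of two free, unhindered phenols with a methyl electrophile under mild carbonate base.

**Step 5**
Reactants: 14 1,3-dimethoxy-5-pentylbenzene
Product: 16 2,4-dimethoxy-6-pentylbenzaldehyde, via aryl iminium chloride 15 (not isolated)
Conditions: POCl3, DMF, 0 °C then 70 °C; then ice-water, rt
Reagents that add atoms: N,N-dimethylformamide, CN(C)C=O; water, O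
Why: Vilsmeier–Haack formylation, in which the bulky chloroiminium electrophile attacks the position ortho to one methoxy and para to the other (the two such positions are equivalent by symmetry) in preference to the crowded position between the two methoxy groups, and hydrolysis of iminium salt 15 releases the aldehyde.

**Step 6**
Reactants: 16 2,4-dimethoxy-6-pentylbenzaldehyde
Product: 17 2,4-dimethoxy-6-pentylbenzoic acid
Conditions: NaClO2, NaH2PO4, 2-methylbut-2-ene (excess), t-BuOH/H2O, rt
Reagents that add atoms: sodium chlorite, [Na+].[O-]Cl=O
Why: Pinnick oxidation converts the aryl aldehyde into the acid under buffered conditions, and the alkene scavenger removes hypochlorous acid before it can chlorinate the electron-rich ring.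

**Step 7**
Reactants: 17 2,4-dimethoxy-6-pentylbenzoic acid; 12 benzyl 2,4-dihydroxy-6-propylbenzoate
Product: 19 benzyl 4-[(2,4-dimethoxy-6-pentylbenzoyl)oxy]-2-hydroxy-6-propylbenzoate, via mixed trifluoroacetic anhydride 18 (not isolated)
Conditions: TFAA, PhMe, rt
Reagents that add atoms: none
Why: Mixed-anhydride esterification, in which anhydride 18 of the electron-rich, di-ortho-substituted acid transfers its aroyl group to the free 4-hydroxyl of 12, whereas the 2-hydroxyl is hydrogen-bonded to the benzyl ester carbonyl, crowded and much less nucleophilic.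

**Step 8**
Reactants: 19 benzyl 4-[(2,4-dimethoxy-6-pentylbenzoyl)oxy]-2-hydroxy-6-propylbenzoate
Product: 20 benzyl 4-[(2,4-dimethoxy-6-pentylbenzoyl)oxy]-2-methoxy-6-propylbenzoate
Conditions: MeI (excess), anhydrous K2CO3, dry acetone, reflux
Reagents that add atoms: iodomethane, CI
Why: Williamson O-methylation of the one remaining phenol; carbonate in dry acetone is non-nucleophilic and the depside carbonyl is shielded by its ortho pentyl and methoxy groups, so both esters should persist while the chelated phenoxide is alkylated.

**Step 9**
Reactants: 20 benzyl 4-[(2,4-dimethoxy-6-pentylbenzoyl)oxy]-2-methoxy-6-propylbenzoate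
Product: 21 4-[(2,4-dimethoxy-6-pentylbenzoyl)oxy]-2-methoxy-6-propylbenzoic acid
Conditions: H2 (1 atm), 10% Pd/C, EtOAc, rt
Reagents that add atoms: none
Why: Catalytic hydrogenolysis cleaves only the benzylic C–O bond of the benzyl ester under neutral conditions, leaving the aryl ester, the methyl ethers and both arenes untouched.

**Compound list**
1 | 2,2,6-trimethyl-4H-1,3-dioxin-4-one | CC1=CC(=O)OC(C)(C)O1 | starting material
2 | lithium 2,2-dimethyl-6-methylidene-6H-1,3-dioxin-4-olate (lithium dienolate of 1) | [Li]OC1=CC(=C)OC(C)(C)O1 | intermediate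
3 | 2,2-dimethyl-6-(2-oxopropyl)-4H-1,3-dioxin-4-one | CC(=O)CC1=CC(=O)OC(C)(C)O1 | intermediate
4 | N-methoxy-N-methylbutanamide | CCCC(=O)N(C)OC | starting material
5 | dilithium dianion of 3 (terminal enolate plus ring dienolate) | [Li]OC(=C)C=C1C=C(O[Li])OC(C)(C)O1 | intermediate
6 | dilithium salt of the tetrahedral adduct of 5 and 4 | CCCC(O[Li])(N(C)OC)CC(=O)C=C1C=C(O[Li])OC(C)(C)O1 | intermediate
7 | 6-(2,4-dioxoheptyl)-2,2-dimethyl-4H-1,3-dioxin-4-one | CCCC(=O)CC(=O)CC1=CC(=O)OC(C)(C)O1 | intermediate
8 | benzyl alcohol | OCc1ccccc1 | starting material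
9 | 3,5,7-trioxodec-1-en-1-one (acylketene) | CCCC(=O)CC(=O)CC(=O)C=C=O | intermediate
10 | benzyl 3,5,7-trioxodecanoate | CCCC(=O)CC(=O)CC(=O)CC(=O)OCc1ccccc1 | intermediate
11 | benzyl 2-hydroxy-4,6-dioxo-2-propylcyclohexane-1-carboxylate (mixture of stereoisomers, transient) | CCCC1(O)CC(=O)CC(=O)C1C(=O)OCc1ccccc1 | intermediate
12 | benzyl 2,4-dihydroxy-6-propylbenzoate | CCCc1cc(O)cc(O)c1C(=O)OCc1ccccc1 | intermediate
13 | olivetol (5-pentylbenzene-1,3-diol) | CCCCCc1cc(O)cc(O)c1 | starting material
14 | 1,3-dimethoxy-5-pentylbenzene | CCCCCc1cc(OC)cc(OC)c1 | intermediate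
15 | (2,4-dimethoxy-6-pentylbenzylidene)dimethyliminium chloride | CCCCCc1cc(OC)cc(OC)c1C=[N+](C)C.[Cl-] | intermediate
16 | 2,4-dimethoxy-6-pentylbenzaldehyde | CCCCCc1cc(OC)cc(OC)c1C=O | intermediate
17 | 2,4-dimethoxy-6-pentylbenzoic acid | CCCCCc1cc(OC)cc(OC)c1C(=O)O | intermediate
18 | 2,4-dimethoxy-6-pentylbenzoic trifluoroacetic anhydride | CCCCCc1cc(OC)cc(OC)c1C(=O)OC(=O)C(F)(F)F | intermediate
19 | benzyl 4-[(2,4-dimethoxy-6-pentylbenzoyl)oxy]-2-hydroxy-6-propylbenzoate | CCCCCc1cc(OC)cc(OC)c1C(=O)Oc1cc(CCC)c(C(=O)OCc2ccccc2)c(O)c1 | intermediate
20 | benzyl 4-[(2,4-dimethoxy-6-pentylbenzoyl)oxy]-2-methoxy-6-propylbenzoate | CCCCCc1cc(OC)cc(OC)c1C(=O)Oc1cc(CCC)c(C(=O)OCc2ccccc2)c(OC)c1 | intermediate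
21 | 4-[(2,4-dimethoxy-6-pentylbenzoyl)oxy]-2-methoxy-6-propylbenzoic acid | CCCCCc1cc(OC)cc(OC)c1C(=O)Oc1cc(CCC)c(C(=O)O)c(OC)c1 | target

**Total step count:** 9
**Longest linear sequence:** 6 steps (1, 2, 3, 7, 8, 9; the ring-A branch 4, 5, 6, 7, 8, 9 is equally long)

**Steps most likely to fail**

1. Step 3. The acylketene may be captured by its own enol oxygen before the alcohol reaches it, or the open triketo ester may close through oxygen or in the Claisen sense, so that pyranone-type material forms in place of the arene. The fallback closes the ring before the ester is installed. It sets out from 7: triethylamine in CH2Cl2 at rt should effect the same aldol C–C closure with the dioxinone ring still in place and give 7-hydroxy-2,2-dimethyl-5-propyl-4H-1,3-benzodioxin-4-one F1. Irradiation of F1 at about 300 nm with benzyl alcohol in CH2Cl2 (photochemical cycloreversion to the quinoketene, then capture by the alcohol) would give the benzyl ester, and the route is rejoined at 12.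

2. Step 2. Addition of the dianion to the weakly electrophilic amide may be slow, so that warming is needed and the dianion decays, and the polycarbonyl product may self-condense during work-up or chromatography. The fallback introduces the butanoyl group by soft enolisation of an ester-activated methylene. It sets out from 1. Monoallyl malonate is first activated with benzotriazole and SOCl2 as allyl 3-(1H-benzotriazol-1-yl)-3-oxopropanoate F2. The lithium dienolate of 1 (in excess) is C-acylated with it to give allyl 4-(2,2-dimethyl-4-oxo-4H-1,3-dioxin-6-yl)-3-oxobutanoate F3. MgCl2 and pyridine with butanoyl chloride in CH2Cl2 at 0 °C should acylate the doubly activated carbon and give allyl 2-butanoyl-4-(2,2-dimethyl-4-oxo-4H-1,3-dioxin-6-yl)-3-oxobutanoate F4. Pd(PPh3)4 with morpholine in THF (Tsuji–Trost deallylation) followed by spontaneous decarboxylation of the β-keto acid returns the route at 7.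

3. Step 8. Alkylation of the hydrogen-bonded phenol may be sluggish, and prolonged exposure to base may cause acyl transfer or cleavage at the depside ester. The fallback installs the methyl ether before the two rings are joined. It sets out from 12. Allyl bromide and K2CO3 in acetone at rt should alkylate only the free 4-hydroxyl and give benzyl 2-hydroxy-6-propyl-4-(prop-2-en-1-yloxy)benzoate F5. MeI and K2CO3 in DMF, now without any aryl ester present, give benzyl 2-methoxy-6-propyl-4-(prop-2-en-1-yloxy)benzoate F6. Pd(PPh3)4 with morpholine in THF removes the allyl ether and gives benzyl 4-hydroxy-2-methoxy-6-propylbenzoate F7. Esterification of F7 with acid 17 under the TFAA conditions of step 7 rejoins the route at 20.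

**Further compounds**
F1 | step 3 | 7-hydroxy-2,2-dimethyl-5-propyl-4H-1,3-benzodioxin-4-one | CCCc1cc(O)cc2OC(C)(C)OC(=O)c12
F2 | step 2 | allyl 3-(1H-benzotriazol-1-yl)-3-oxopropanoate | C=CCOC(=O)CC(=O)n1nnc2ccccc12
F3 | step 2 | allyl 4-(2,2-dimethyl-4-oxo-4H-1,3-dioxin-6-yl)-3-oxobutanoate | C=CCOC(=O)CC(=O)CC1=CC(=O)OC(C)(C)O1
F4 | step 2 | allyl 2-butanoyl-4-(2,2-dimethyl-4-oxo-4H-1,3-dioxin-6-yl)-3-oxobutanoate | C=CCOC(=O)C(C(=O)CCC)C(=O)CC1=CC(=O)OC(C)(C)O1
F5 | step 8 | benzyl 2-hydroxy-6-propyl-4-(prop-2-en-1-yloxy)benzoate | CCCc1cc(OCC=C)cc(O)c1C(=O)OCc1ccccc1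
F6 | step 8 | benzyl 2-methoxy-6-propyl-4-(prop-2-en-1-yloxy)benzoate | CCCc1cc(OCC=C)cc(OC)c1C(=O)OCc1ccccc1
F7 | step 8 | benzyl 4-hydroxy-2-methoxy-6-propylbenzoate | CCCc1cc(O)cc(OC)c1C(=O)OCc1ccccc1
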